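**Plan**
- Retrosynthesis: the C8 carbinol (OH and C17 methyl) is traced back to an exocyclic C8=C17 alkene and then to a C8 ketone. Ring B is cut at C6–C7 as an aldol retron, with C7 as the methyl of the C8 ketone and C6 as an aldehyde on C5.
- The open keto aldehyde is the hydrolysed form of ring A fused to a temporary oxacycle in which an oxygen stands in for C7. This is cut at C4–C5 and C9–C10 (bromonium bicyclisation of an allyl vinyl ether), then at O–C8 into a C10 bromochloro allylic alcohol and a C9 alkenylboron piece from (R)-linalool.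
- Forward: ring A and the oxacycle form together, the oxacycle is opened by hydrolysis, and carbocyclic ring B closes last through C6–C7.
- Stereochemistry: C3 by catalytic enantioselective bromochlorination; C5 and C10 relayed from C3 in the chair–chair bicyclisation; C9 by equilibration in the key step; C8 by epoxidation anti to the axial C10 methyl; C13 bought with (R)-linalool.
- Enabling feature: C8 of ring B is a carbinol flanked by C7 and C9. At the ketone level C7 is an enolisable methyl placed 1,5 to C6, C9 is an epimerisable centre, and C5 of ring A carries C6 as an aldehyde.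

Key step: step 14

Remark: labdane numbering is used for atoms (ring A = C1–C5, C10; ring B = C5–C10). The SMILES is read as written, i.e. the antipodal labdane nucleus with equatorial C3–Br and 13R. The geometry of the enol ether double bond is left open on purpose because C9 is equilibrated later.

**Step 1**
Reactants: 1 3-methylbut-2-en-1-ol (prenol)
Product: 2 (2R)-2-bromo-3-chloro-3-methylbutan-1-ol
Conditions: NBS, ClTi(OiPr)3, chiral tridentate Schiff-base ligand (20 mol %, the enantiomer that gives the R product), hexanes, −20 °C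
Reagents that add atoms: N-bromosuccinimide O=C1CCC(=O)N1Br; chlorotitanium triisopropoxide CC(C)O[Ti](Cl)(OC(C)C)OC(C)C
Why: Catalytic enantioselective bromochlorination of an allylic alcohol: the titanium-bound alkoxide holds the alkene in the chiral ligand pocket and chloride is delivered anti to the bromonium at the tertiary carbon, so the ligand sets the C3 bromide (R).

**Step 2**
Reactants: 2 (2R)-2-bromo-3-chloro-3-methylbutan-1-ol
Product: 3 (2R)-2-bromo-3-chloro-3-methylbutyl trifluoromethanesulfonate
Conditions: Tf2O, 2,6-lutidine, CH2Cl2, −78 °C (used crude)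
Reagents that add atoms: triflic anhydride O=S(=O)(OS(=O)(=O)C(F)(F)F)C(F)(F)F
Why: O-Sulfonylation of the primary alcohol at low temperature gives the primary triflate needed for C–C bond formation without touching the vicinal bromochloride.

**Step 3**
Reactants: 3 (2R)-2-bromo-3-chloro-3-methylbutyl trifluoromethanesulfonate; 4 methyl acetoacetate
Product: 6 methyl (6R)-6-bromo-7-chloro-7-methyl-3-oxooctanoate, via acetoacetate dianion 5 (not isolated)
Conditions: NaH, THF, 0 °C; n-BuLi, 0 °C; then 3, −78 to −20 °C; aq. HCl
Reagents that add atoms: none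
Why: Dianion γ-alkylation of a β-keto ester: the terminal carbanion of 5 displaces the primary triflate (SN2) and so adds C1, C10, C5 and C6 in one operation, while C3 is not involved.

**Step 4**
Reactants: 6 methyl (6R)-6-bromo-7-chloro-7-methyl-3-oxooctanoate
Product: 7 methyl (2Z,6R)-6-bromo-7-chloro-7-methyl-3-(trifluoromethanesulfonyloxy)oct-2-enoate
Conditions: KN(SiMe3)2, THF, −78 °C; PhNTf2, −78 to 0 °C
Reagents that add atoms: N-phenylbis(trifluoromethanesulfonimide) O=S(=O)(N(c1ccccc1)S(=O)(=O)C(F)(F)F)C(F)(F)F
Why: Enol triflate formation through the chelated potassium enolate of the β-keto ester should give the Z enol triflate.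

**Step 5**
Reactants: 7 methyl (2Z,6R)-6-bromo-7-chloro-7-methyl-3-(trifluoromethanesulfonyloxy)oct-2-enoate
Product: 8 methyl (2E,6R)-6-bromo-7-chloro-3,7-dimethyloct-2-enoate
Conditions: MeZnCl, Pd(PPh3)4 (5 mol %), THF, 23 °C
Reagents that add atoms: methylzinc chloride C[Zn]Cl
Why: Negishi cross-coupling proceeds with retention of alkene geometry, so the Z triflate becomes the E trisubstituted enoate (the geranyl geometry needed for a trans ring fusion), and oxidative addition of the enol triflate to zerovalent palladium is much faster than that of the secondary alkyl bromide.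

**Step 6**
Reactants: 8 methyl (2E,6R)-6-bromo-7-chloro-3,7-dimethyloct-2-enoate
Product: 9 (2E,6R)-6-bromo-7-chloro-3,7-dimethyloct-2-en-1-ol
Conditions: i-Bu2AlH, CH2Cl2, −78 °C; aq. sodium potassium tartrate
Reagents that add atoms: none
Why: 1,2-Reduction of the conjugated ester by the aluminium hydride at low temperature gives the allylic alcohol and leaves both carbon–halogen bonds alone.

**Step 7**
Reactants: 10 (R)-linalool
Product: 11 tert-butyl{[(3R)-3,7-dimethylocta-1,6-dien-3-yl]oxy}dimethylsilane
Conditions: TBSOTf, 2,6-lutidine, CH2Cl2, 0 to 23 °C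
Reagents that add atoms: tert-butyldimethylsilyl triflate CC(C)(C)[Si](C)(C)OS(=O)(=O)C(F)(F)F
Why: Silylation of the hindered tertiary allylic alcohol with the silyl triflate protects C13–OH as an ether that should be stable to base, fluoroborate formation, buffered ionising solvent, peracid and hydride.

**Step 8**
Reactants: 11 tert-butyl{[(3R)-3,7-dimethylocta-1,6-dien-3-yl]oxy}dimethylsilane
Product: 12 (4R)-4-(tert-butyldimethylsilyloxy)-4-methylhex-5-enal
Conditions: O3 (dosed to a dye end-point), CH2Cl2–MeOH, −78 °C; Me2S
Reagents that add atoms: ozone [O-][O+]=O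
Why: Ozonolysis is chemoselective for the electron-rich trisubstituted alkene over the monosubstituted vinyl group and gives the aldehyde whose carbonyl carbon is C9.

**Step 9**
Reactants: 12 (4R)-4-(tert-butyldimethylsilyloxy)-4-methylhex-5-enal; 13 1,1-bis(pinacolboryl)ethane
Product: 15 tert-butyldimethyl{[(3R)-3-methyl-7-(4,4,5,5-tetramethyl-1,3,2-dioxaborolan-2-yl)octa-1,6-dien-3-yl]oxy}silane (E/Z mixture), via lithiated diboronate 14 (not isolated)
Conditions: Li(tmp) (lithium 2,2,6,6-tetramethylpiperidide), THF, 0 °C; then 12, −78 to 23 °C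
Reagents that add atoms: none
Why: Boron-Wittig olefination: the α-boryl carbanion 14 adds to the aldehyde and syn B–O elimination gives the trisubstituted alkenyl boronate that carries C8 and its methyl (C7), the alkene geometry being of no consequence for the route.

**Step 10**
Reactants: 15 alkenyl pinacol boronate (E/Z mixture)
Product: 16 potassium [(6R)-6-(tert-butyldimethylsilyloxy)-6-methylocta-2,7-dien-2-yl]trifluoroborate (E/Z mixture)
Conditions: KHF2, MeOH–H2O, 23 °C
Reagents that add atoms: potassium hydrogen difluoride F[H-]F.[K+]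
Why: Conversion of the pinacol boronate into the trifluoroborate salt gives the stable, readily transmetalating partner for the oxidative C–O coupling.

**Step 11**
Reactants: 9 (2E,6R)-6-bromo-7-chloro-3,7-dimethyloct-2-en-1-ol; 16 potassium alkenyltrifluoroborate
Product: 17 (2E,6R)-6-bromo-7-chloro-3,7-dimethyloct-2-en-1-yl (6R)-6-(tert-butyldimethylsilyloxy)-6-methylocta-2,7-dien-2-yl ether (enol ether E/Z mixture)
Conditions: Cu(OAc)2·H2O (20 mol %), DMAP, 4 Å MS, O2 (1 atm), CH2Cl2, 23 °C; chromatography on Et3N-deactivated silica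
Reagents that add atoms: none
Why: Chan–Lam oxidative C–O coupling of an alkenyl trifluoroborate with a primary allylic alcohol forms the O–C8 bond at room temperature under nearly neutral conditions that the bromochloride and the acid-labile enol ether should both tolerate.

**Step 12**
Reactants: 17 allyl vinyl ether
Product: 20 3-bromo-6-hydroxy-13-(tert-butyldimethylsilyloxy)-17-nor-6,7-secolabd-14-en-8-one (C9 epimers; in equilibrium with its cyclic hemiketal), via bromonium ion 18 (not isolated), via oxocarbenium ion 19 (not isolated)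
Conditions: (CF3)2CHOH, 2,6-di-tert-butyl-4-methylpyridine, 0 to 23 °C; then THF–H2O, PPTS (cat.), 23 °C
Reagents that add atoms: water O
Why: Proposed new method: in hexafluoroisopropanol the tertiary C4–Cl bond ionises with anchimeric help from the C3 bromine to give the enantiopure bromonium ion 18, the E C5=C10 alkene attacks C4 through a chair (ring A, 6-endo-trig, bromine equatorial), and the C10 cation is captured at C9 by the tethered enol ether (second chair, 6-endo-trig) to give oxocarbenium ion 19, which water hydrolyses to 20; the closest known reaction types are the enantiospecific bromonium polyene cyclisation started by solvolysis of a vicinal bromochloride and the cation–olefin cyclisation terminated by an enol ether, combined here with the enol ether oxygen in the tether; C5 and C10 are relayed from C3 through the trans-anti chair–chair transition state, C9 is left uncontrolled on purpose, and the hindered pyridine removes HCl so that the enol ether and the allylic silyl ether are not protonated.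

**Step 13**
Reactants: 20 hydroxy ketone (C9 epimers)
Product: 21 3-bromo-8-oxo-13-(tert-butyldimethylsilyloxy)-17-nor-6,7-secolabd-14-en-6-al (C9 epimers)
Conditions: Dess–Martin periodinane, pyridine, CH2Cl2, 0 to 23 °C
Reagents that add atoms: none
Why: Dess–Martin oxidation of the hindered primary alcohol, which reacts through the open hydroxy ketone form, gives the C6 aldehyde under buffered conditions.

**Step 14**
Reactants: 21 keto aldehyde (C9 epimers)
Product: 23 3-bromo-13-(tert-butyldimethylsilyloxy)-17-norlabda-6,14-dien-8-one (trans ring fusion; C9 side chain equatorial), via aldol adduct 22 (not isolated)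
Conditions: KOH, MeOH, 23 to 50 °C
Reagents that add atoms: none
Why: Hydroxide reversibly enolises the C8 methyl ketone toward C7; the C7 enolate adds to the C6 aldehyde and E1cB loss of water from aldol 22 gives the conjugated C6=C7–C8=O enone, which drains all equilibria. The closest known reaction type is the intramolecular aldol condensation of a 1,5-keto aldehyde, the ring-closing half of a Robinson annulation. Ring B closes by 6-(enolendo)-exo-trig attack of C7 on C6, whereas the other enolates (C9 on C6, C5 on C8) could only give four-membered rings. No new stereocentre remains in the product; C9 (α to the C8 ketone) and C5 (α to the aldehyde, vinylogous in the enone) are under thermodynamic control and should settle with the C9 side chain equatorial and the ring fusion trans, so both C9 epimers of 21 converge on 23, with the quaternary C10 and C3 as fixed anchors. The step needs C-selective ring closure without loss of HBr, which the absence of any other six-membered aldol pathway and the equatorial C3 bromide (no antiperiplanar hydrogen) should secure.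

**Step 15**
Reactants: 23 enone
Product: 24 3-bromo-13-(tert-butyldimethylsilyloxy)-17-norlabd-14-en-8-one
Conditions: [(Ph3P)CuH]6, H2O, benzene–THF, 23 °C
Reagents that add atoms: none
Why: Conjugate reduction with the phosphine copper hydride is selective for the enone over the vinyl group and the alkyl bromide, and protonation of the copper enolate should give the ketone with the C9 side chain equatorial.

**Step 16**
Reactants: 24 ketone
Product: 25 3-bromo-13-(tert-butyldimethylsilyloxy)labda-8(17),14-diene
Conditions: Ph3PCH3Br, KOt-Bu, toluene, 23 to 80 °C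
Reagents that add atoms: methyltriphenylphosphonium bromide C[P+](c1ccccc1)(c1ccccc1)c1ccccc1.[Br-]
Why: Wittig methylenation of the C8 ketone installs C17 as an exocyclic methylene, and the equatorial bromide, which has no antiperiplanar hydrogen, should survive the basic ylide.

**Step 17**
Reactants: 25 exocyclic alkene
Product: 26 3-bromo-8,17-epoxy-13-(tert-butyldimethylsilyloxy)labd-14-ene (epoxide oxygen anti to the C10 methyl)
Conditions: mCPBA, NaHCO3, CH2Cl2, 0 °C
Reagents that add atoms: 3-chloroperoxybenzoic acid OOC(=O)c1cccc(Cl)c1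
Why: Prilezhaev epoxidation is selective for the 1,1-disubstituted C8=C17 alkene over the monosubstituted vinyl group, and the peracid approaches anti to the axial C10 methyl, which places the oxygen equatorial at C8 and so sets C8.

**Step 18**
Reactants: 26 spiro-epoxide
Product: 27 3-bromo-13-(tert-butyldimethylsilyloxy)labd-14-en-8-ol
Conditions: LiAlH4, THF, 0 to 23 °C
Reagents that add atoms: none
Why: Hydride opens the spiro-epoxide by SN2 at the primary C17, which leaves the tertiary C8 alcohol equatorial and the C8 methyl axial and syn to the C10 methyl, while the equatorial neopentyl-type bromide should be inert to SN2.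

**Step 19**
Reactants: 27 silyl ether
Product: 28 (3R,5S,8S,9S,10R,13R)-3-bromolabd-14-ene-8,13-diol (target)
Conditions: Bu4NF, THF, 23 to 50 °C
Reagents that add atoms: none
Why: Fluoride-induced desilylation frees the tertiary C13 alcohol without acid, so the allylic carbinol cannot ionise.

**Compound list**
1 | 3-methylbut-2-en-1-ol (prenol) | CC(C)=CCO | starting material
2 | (2R)-2-bromo-3-chloro-3-methylbutan-1-ol | OC[C@@H](Br)C(C)(C)Cl | intermediate
3 | (2R)-2-bromo-3-chloro-3-methylbutyl trifluoromethanesulfonate | O=S(=O)(OC[C@@H](Br)C(C)(C)Cl)C(F)(F)F | intermediate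
4 | methyl acetoacetate | COC(=O)CC(C)=O | starting material
5 | methyl acetoacetate dianion, sodium lithium salt (not isolated) | [Na+].[Li+].[CH2-]C(=O)[CH-]C(=O)OC | intermediate
6 | methyl (6R)-6-bromo-7-chloro-7-methyl-3-oxooctanoate | COC(=O)CC(=O)CC[C@@H](Br)C(C)(C)Cl | intermediate
7 | methyl (2Z,6R)-6-bromo-7-chloro-7-methyl-3-(trifluoromethanesulfonyloxy)oct-2-enoate | COC(=O)/C=C(\OS(=O)(=O)C(F)(F)F)CC[C@@H](Br)C(C)(C)Cl | intermediate
8 | methyl (2E,6R)-6-bromo-7-chloro-3,7-dimethyloct-2-enoate | COC(=O)/C=C(\C)CC[C@@H](Br)C(C)(C)Cl | intermediate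
9 | (2E,6R)-6-bromo-7-chloro-3,7-dimethyloct-2-en-1-ol | OC/C=C(\C)CC[C@@H](Br)C(C)(C)Cl | intermediate
10 | (R)-linalool, (3R)-3,7-dimethylocta-1,6-dien-3-ol | C=C[C@](C)(O)CCC=C(C)C | starting material
11 | tert-butyl{[(3R)-3,7-dimethylocta-1,6-dien-3-yl]oxy}dimethylsilane | C=C[C@](C)(O[Si](C)(C)C(C)(C)C)CCC=C(C)C | intermediate
12 | (4R)-4-(tert-butyldimethylsilyloxy)-4-methylhex-5-enal | C=C[C@](C)(O[Si](C)(C)C(C)(C)C)CCC=O | intermediate
13 | 1,1-bis(pinacolboryl)ethane | CC(B1OC(C)(C)C(C)(C)O1)B1OC(C)(C)C(C)(C)O1 | starting material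
14 | lithiated 1,1-bis(pinacolboryl)ethane (not isolated) | [Li+].C[C-](B1OC(C)(C)C(C)(C)O1)B1OC(C)(C)C(C)(C)O1 | intermediate
15 | tert-butyldimethyl{[(3R)-3-methyl-7-(4,4,5,5-tetramethyl-1,3,2-dioxaborolan-2-yl)octa-1,6-dien-3-yl]oxy}silane, E/Z mixture at the boryl alkene | C=C[C@](C)(O[Si](C)(C)C(C)(C)C)CCC=C(C)B1OC(C)(C)C(C)(C)O1 | intermediate
16 | potassium [(6R)-6-(tert-butyldimethylsilyloxy)-6-methylocta-2,7-dien-2-yl]trifluoroborate, E/Z mixture | C=C[C@](C)(O[Si](C)(C)C(C)(C)C)CCC=C(C)[B-](F)(F)F.[K+] | intermediate
17 | allyl vinyl ether: (2E,6R)-6-bromo-7-chloro-3,7-dimethyloct-2-en-1-yl (6R)-6-(tert-butyldimethylsilyloxy)-6-methylocta-2,7-dien-2-yl ether, enol ether E/Z mixture | C=C[C@](C)(O[Si](C)(C)C(C)(C)C)CCC=C(C)OC/C=C(\C)CC[C@@H](Br)C(C)(C)Cl | intermediate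
18 | bromonium ion of 17, bromine bridging C3 and C4, chloride counter-ion (not isolated) | C=C[C@](C)(O[Si](C)(C)C(C)(C)C)CCC=C(C)OC/C=C(\C)CC[C@H]1[Br+]C1(C)C.[Cl-] | intermediate
19 | bicyclic oxocarbenium ion: ring A trans-fused to a six-membered ring with oxygen in the place of C7, C8 cationic, chloride counter-ion (not isolated) | C=C[C@](C)(O[Si](C)(C)C(C)(C)C)CCC1C(C)=[O+]C[C@@H]2C(C)(C)[C@H](Br)CC[C@@]12C.[Cl-] | intermediate
20 | 3-bromo-6-hydroxy-13-(tert-butyldimethylsilyloxy)-17-nor-6,7-secolabd-14-en-8-one: ring A with equatorial 3R bromide, equatorial CH2OH on C5 trans to the C9 chain on C10; C9 epimers | C=C[C@](C)(O[Si](C)(C)C(C)(C)C)CCC(C(C)=O)[C@]1(C)CC[C@@H](Br)C(C)(C)[C@H]1CO | intermediate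
21 | 3-bromo-8-oxo-13-(tert-butyldimethylsilyloxy)-17-nor-6,7-secolabd-14-en-6-al, C9 epimers | C=C[C@](C)(O[Si](C)(C)C(C)(C)C)CCC(C(C)=O)[C@]1(C)CC[C@@H](Br)C(C)(C)[C@H]1C=O | intermediate
22 | aldol adduct 3-bromo-6-hydroxy-13-(tert-butyldimethylsilyloxy)-17-norlabd-14-en-8-one, C6 and C9 epimers (not isolated) | C=C[C@](C)(O[Si](C)(C)C(C)(C)C)CCC1[C@]2(C)CC[C@@H](Br)C(C)(C)[C@H]2C(O)CC1=O | intermediate
23 | 3-bromo-13-(tert-butyldimethylsilyloxy)-17-norlabda-6,14-dien-8-one, trans ring fusion, C9 side chain equatorial | C=C[C@](C)(O[Si](C)(C)C(C)(C)C)CC[C@H]1[C@]2(C)CC[C@@H](Br)C(C)(C)[C@H]2C=CC1=O | intermediate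
24 | 3-bromo-13-(tert-butyldimethylsilyloxy)-17-norlabd-14-en-8-one | C=C[C@](C)(O[Si](C)(C)C(C)(C)C)CC[C@H]1[C@]2(C)CC[C@@H](Br)C(C)(C)[C@H]2CCC1=O | intermediate
25 | 3-bromo-13-(tert-butyldimethylsilyloxy)labda-8(17),14-diene | C=C[C@](C)(O[Si](C)(C)C(C)(C)C)CC[C@H]1[C@]2(C)CC[C@@H](Br)C(C)(C)[C@H]2CCC1=C | intermediate
26 | 3-bromo-8,17-epoxy-13-(tert-butyldimethylsilyloxy)labd-14-ene, epoxide oxygen anti to the C10 methyl | C=C[C@](C)(O[Si](C)(C)C(C)(C)C)CC[C@H]1[C@]2(C)CC[C@@H](Br)C(C)(C)[C@H]2CC[C@@]13CO3 | intermediate
27 | 3-bromo-13-(tert-butyldimethylsilyloxy)labd-14-en-8-ol, configured as the target | C=C[C@](C)(O[Si](C)(C)C(C)(C)C)CC[C@H]1[C@]2(C)CC[C@@H](Br)C(C)(C)[C@H]2CC[C@]1(C)O | intermediate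
28 | (3R,5S,8S,9S,10R,13R)-3-bromolabd-14-ene-8,13-diol, CNP0150870.4 | C=C[C@](C)(O)CC[C@H]1[C@]2(C)CC[C@@H](Br)C(C)(C)[C@H]2CC[C@]1(C)O | target

**Totals**
Total step count: 19. Longest linear sequence: 15 steps (steps 1–6, then 11–19).

**Steps most likely to fail**

Step 12 (proposed new method). What may go wrong: protonation or solvolysis of the enol ether, or its [3,3] rearrangement, outruns ionisation of the chloride; or the C10 cation loses a proton before C9 can trap it. The fallback separates the two C–C bond formations with known chemistry and sets out from 9 and 15. Alcohol 9 is acetylated (Ac2O, pyridine) to (2E,6R)-6-bromo-7-chloro-3,7-dimethyloct-2-en-1-yl acetate F1. Solvolysis of F1 in (CF3)2CHOH, the known bromochloride-initiated monocyclisation with the alkene as the only nucleophile, should give [3-bromo-2,2-dimethyl-6-methylidenecyclohexyl]methyl acetate F2, with Br and CH2OAc cis and equatorial. Dry HCl in CH2Cl2 at −78 °C adds to the exocyclic alkene to give the tertiary chloride [3-bromo-6-chloro-2,2,6-trimethylcyclohexyl]methyl acetate F3. In parallel, 15 is oxidised (NaBO3·4H2O, THF–H2O) to (6R)-6-(tert-butyldimethylsilyloxy)-6-methyloct-7-en-2-one F4, which is converted (Me3SiCl, Et3N, DMF, heat) into its more substituted trimethylsilyl enol ether F5. Lewis-acid-mediated α-tert-alkylation of F5 with F3 (ZnCl2, CH2Cl2, −40 to 0 °C), in which the enol ether should approach the C10 cation anti to the syn-axial C4 methyl, gives the acetoxy ketone F6. Methanolysis (K2CO3, MeOH) returns the route at 20.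

Step 11. What may go wrong: slow transmetalation of the hindered α-methyl alkenylboron partner, so that protodeboronation or copper-mediated oxidation of the allylic alcohol takes over. The fallback reverses the polarity of the alkenyl partner and sets out from 15 and 9. Iododeboronation of 15 (NaOH, I2, THF–H2O) gives the alkenyl iodide tert-butyl{[(3R)-7-iodo-3-methylocta-1,6-dien-3-yl]oxy}dimethylsilane F7. Ullmann-type C–O coupling of F7 with 9 (CuI, 3,4,7,8-tetramethyl-1,10-phenanthroline, Cs2CO3, toluene, 80 °C, kept below the onset of sigmatropic rearrangement) comes back to the route at 17.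

Step 3. What may go wrong: the strongly basic dianion removes the C3 proton of the β-bromo triflate and elimination competes with substitution at the hindered primary carbon. The fallback uses a softer aza-enolate and a different route to the E alkene, setting out from 3. Alkylation of 3 with lithiated acetone N,N-dimethylhydrazone (LiN(i-Pr)2, THF, −78 °C) gives the hydrazone F8 of (5R)-5-bromo-6-chloro-6-methylheptan-2-one. Mild hydrolysis (aq. oxalic acid, Et2O) frees (5R)-5-bromo-6-chloro-6-methylheptan-2-one F9. Horner–Wadsworth–Emmons olefination of F9 with trimethyl phosphonoacetate (NaH, THF), followed by removal of the minor Z isomer, comes back to the route at 8 and makes steps 4 and 5 unnecessary.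

**Further compounds**
F1 | step 12 | (2E,6R)-6-bromo-7-chloro-3,7-dimethyloct-2-en-1-yl acetate | CC(=O)OC/C=C(\C)CC[C@@H](Br)C(C)(C)Cl
F2 | step 12 | [3-bromo-2,2-dimethyl-6-methylidenecyclohexyl]methyl acetate, Br (3R) and CH2OAc cis and equatorial | C=C1CC[C@@H](Br)C(C)(C)[C@H]1COC(C)=O
F3 | step 12 | [3-bromo-6-chloro-2,2,6-trimethylcyclohexyl]methyl acetate, epimers at the chloride carbon | CC1(Cl)CC[C@@H](Br)C(C)(C)[C@H]1COC(C)=O
F4 | step 12 | (6R)-6-(tert-butyldimethylsilyloxy)-6-methyloct-7-en-2-one | C=C[C@](C)(O[Si](C)(C)C(C)(C)C)CCCC(C)=O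
F5 | step 12 | tert-butyldimethyl{[(3R)-3-methyl-7-(trimethylsilyloxy)octa-1,6-dien-3-yl]oxy}silane, E/Z mixture | C=C[C@](C)(O[Si](C)(C)C(C)(C)C)CCC=C(C)O[Si](C)(C)C
F6 | step 12 | 6-acetoxy-3-bromo-13-(tert-butyldimethylsilyloxy)-17-nor-6,7-secolabd-14-en-8-one, C9 epimers | C=C[C@](C)(O[Si](C)(C)C(C)(C)C)CCC(C(C)=O)[C@]1(C)CC[C@@H](Br)C(C)(C)[C@H]1COC(C)=O
F7 | step 11 | tert-butyl{[(3R)-7-iodo-3-methylocta-1,6-dien-3-yl]oxy}dimethylsilane, E/Z mixture | C=C[C@](C)(O[Si](C)(C)C(C)(C)C)CCC=C(C)I
F8 | step 3 | (5R)-5-bromo-6-chloro-6-methylheptan-2-one N,N-dimethylhydrazone | CN(C)N=C(C)CC[C@@H](Br)C(C)(C)Cl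
F9 | step 3 | (5R)-5-bromo-6-chloro-6-methylheptan-2-one | CC(=O)CC[C@@H](Br)C(C)(C)Cl
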